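The disconnection is the C5–C6 bond of the cyclohexene ring (C1 carries the aroyl group, C3=C4 is the alkene, C6 carries phenyl), made by a strain-driven 1,3-carbon shift. Because C6 is benzylic and C5 is allylic to C3=C4, a cyclobutane in which C6 is still bonded to C3 can open to a benzyl/allyl diradical and reclose at C5. One thermal operation thus delivers the six-membered ring, the ring alkene and the C6 stereocentre, with C1 as the controlling spectator. The precursor is an enantioenriched 1-aroyl-2-phenyl-3-alkenylcyclobutane from an asymmetric [2+2] photocycloaddition of silylated cardamonin with myrcene.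

Key step: step 3

Assumption (locants): C1–C6 are the cyclohexene carbons of the target, and the same labels are kept for the corresponding carbons of the cyclobutane, which is therefore the ring C1–C2–C3–C6.

Assumption (sense of induction): the (S,S)-tert-butyl-pybox ligand is taken to give the (1R)-cyclobutane; if the induction runs the other way, the (R,R)-ligand is used instead.

Remark on the precursor: C3 and C6 of the cyclobutane are erased in the ring expansion, so only C1 has to be secured. Material that is epimeric at C3 can be carried forward unseparated, which relaxes the demand for a single all-trans diastereomer.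

Step 1
Reactants: 1 cardamonin; 2 tert-butyldimethylsilyl chloride
Product: 3 (2E)-1-(4-{[tert-butyl(dimethyl)silyl]oxy}-2-hydroxy-6-methoxyphenyl)-3-phenylprop-2-en-1-one
Conditions: TBSCl (1.05 equiv), imidazole (1.2 equiv), CH2Cl2, 0 °C to rt
Reagents that add atoms: tert-butyldimethylsilyl chloride (compound 2), CC(C)(C)[Si](C)(C)Cl
Why: Chemoselective O-silylation of a phenol: the 2'-hydroxyl is locked in a strong hydrogen bond to the ketone and is hindered, so one equivalent of 2 should silylate only the more acidic, exposed 4'-hydroxyl, and no stereocentre is involved.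

Step 2
Reactants: 3 (2E)-1-(4-{[tert-butyl(dimethyl)silyl]oxy}-2-hydroxy-6-methoxyphenyl)-3-phenylprop-2-en-1-one; 4 myrcene (7-methyl-3-methylideneocta-1,6-diene)
Product: 5 (4-{[tert-butyl(dimethyl)silyl]oxy}-2-hydroxy-6-methoxyphenyl)[(1R,2R,3S)-3-(6-methylhepta-1,5-dien-2-yl)-2-phenylcyclobutyl]methanone (all-trans: aroyl and alkenyl on one face, phenyl on the other)
Conditions: Sc(OTf)3 (10 mol %), (S,S)-t-Bu-pybox (15 mol %), Ru(bpy)3(PF6)2 (2.5 mol %), 4 (10 equiv), i-PrOAc/MeCN 3:1, degassed, blue LEDs, rt
Reagents that add atoms: none
Why: Enantioselective Lewis acid-enabled, triplet-sensitised [2+2] photocycloaddition of a 2'-hydroxychalcone with a 1,3-diene: only chalcone chelated through its 2'-hydroxy ketone to the Sc(OTf)3–pybox complex has a triplet energy low enough to be sensitised by Ru(bpy)3(PF6)2, its α-carbon (C1) should add from the unshielded face to the terminal CH2 of the vinyl group of 4 to give a benzyl/allyl diradical that closes at the internal allyl carbon, so the ligand sets C1 and the phenyl-bearing carbon, the E-alkene gives their trans relationship, and closure anti to phenyl sets C3.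

Step 3
Reactants: 5 (4-{[tert-butyl(dimethyl)silyl]oxy}-2-hydroxy-6-methoxyphenyl)[(1R,2R,3S)-3-(6-methylhepta-1,5-dien-2-yl)-2-phenylcyclobutyl]methanone
Product: 6 (4-{[tert-butyl(dimethyl)silyl]oxy}-2-hydroxy-6-methoxyphenyl)[(1R,6R)-4-(4-methylpent-3-en-1-yl)-6-phenylcyclohex-3-en-1-yl]methanone (trans)
Conditions: 5 (chromatographed free of Sc and Ru salts), degassed 1,2-dichlorobenzene (0.01 M), BHT (10 mol %), Ar, base-washed sealed tube, 175 °C
Reagents that add atoms: none
Why: Heat should homolyse the cyclobutane bond C3–C6, which is weakened by ring strain and by benzyl and allyl stabilisation of the two radical ends, and the benzylic C6 then recombines with the far allyl terminus C5 while C3=C4 becomes the ring alkene. The closest known reaction is the thermal vinylcyclobutane-to-cyclohexene rearrangement, a formal 1,3-carbon shift established for 2-aryl- and 2-vinyl-substituted vinylcyclobutanes. The six-membered ring C1–C6 closes by radical–radical coupling at C5–C6 within the cisoid allyl radical, a shape made accessible by the alkyl chain on C4, whereas transoid diradicals can only reclose to the cyclobutane and try again. C6 is planar in the diradical and is re-set under substrate control by the untouched C1 stereocentre, coupling through a half-chair with aroyl and phenyl both pseudo-equatorial to give the trans (1R,6R) product. The step needs C3–C6 to break in preference to C1–C6, which the better radical stabilisation by allyl than by α-acyl secures, and it needs ring closure to outrun fragmentation across C1–C2 to 3 and 4. High dilution, neutral metal-free conditions and a radical inhibitor keep racemic Diels–Alder recombination, enolisation at C1 and polymerisation in check.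

Step 4
Reactants: 6 (4-{[tert-butyl(dimethyl)silyl]oxy}-2-hydroxy-6-methoxyphenyl)[(1R,6R)-4-(4-methylpent-3-en-1-yl)-6-phenylcyclohex-3-en-1-yl]methanone
Product: 7 (2,4-dihydroxy-6-methoxyphenyl)[(1R,6R)-4-(4-methylpent-3-en-1-yl)-6-phenylcyclohex-3-en-1-yl]methanone
Conditions: KHF2 (2.5 equiv), MeOH, rt
Reagents that add atoms: none
Why: Fluoride-induced cleavage of an aryl silyl ether (desilylation): bifluoride in methanol is close to neutral and selective for phenolic silyl ethers, so the C1 and C6 stereocentres and the two trisubstituted alkenes should remain untouched.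

Compound list
1 | cardamonin, (2E)-1-(2,4-dihydroxy-6-methoxyphenyl)-3-phenylprop-2-en-1-one | COc1cc(O)cc(O)c1C(=O)/C=C/c1ccccc1 | starting material
2 | tert-butyldimethylsilyl chloride | CC(C)(C)[Si](C)(C)Cl | starting material
3 | (2E)-1-(4-{[tert-butyl(dimethyl)silyl]oxy}-2-hydroxy-6-methoxyphenyl)-3-phenylprop-2-en-1-one | COc1cc(O[Si](C)(C)C(C)(C)C)cc(O)c1C(=O)/C=C/c1ccccc1 | intermediate
4 | myrcene, 7-methyl-3-methylideneocta-1,6-diene | CC(C)=CCCC(=C)C=C | starting material
5 | (4-{[tert-butyl(dimethyl)silyl]oxy}-2-hydroxy-6-methoxyphenyl)[(1R,2R,3S)-3-(6-methylhepta-1,5-dien-2-yl)-2-phenylcyclobutyl]methanone | COc1cc(O[Si](C)(C)C(C)(C)C)cc(O)c1C(=O)[C@@H]1C[C@H](C(=C)CCC=C(C)C)[C@H]1c1ccccc1 | intermediate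
6 | (4-{[tert-butyl(dimethyl)silyl]oxy}-2-hydroxy-6-methoxyphenyl)[(1R,6R)-4-(4-methylpent-3-en-1-yl)-6-phenylcyclohex-3-en-1-yl]methanone | COc1cc(O[Si](C)(C)C(C)(C)C)cc(O)c1C(=O)[C@@H]1CC=C(CCC=C(C)C)C[C@H]1c1ccccc1 | intermediate
7 | (2,4-dihydroxy-6-methoxyphenyl)[(1R,6R)-4-(4-methylpent-3-en-1-yl)-6-phenylcyclohex-3-en-1-yl]methanone | COc1cc(O)cc(O)c1C(=O)[C@@H]1CC=C(CCC=C(C)C)C[C@H]1c1ccccc1 | target

Total step count: 4. Longest linear sequence: 4 steps (1 to 3 to 5 to 6 to 7).

Steps most likely to fail

Step 3 (ring expansion). After homolysis of C3–C6 the diradical may fragment across C1–C2 instead of closing, and the chalcone and diene set free can then recombine slowly in a racemic Diels–Alder reaction. The ring may also close with the wrong sense at C6, or stereochemical information may leak through enolisation at C1. A cis isomer would have to be removed by chromatography and not epimerised, because inversion at C1 would turn it into the enantiomer of 6. Fallback: the cyclobutane detour would be given up and the ring closed directly by an enantioselective Diels–Alder reaction. Chalcone 3 and myrcene 4 would be combined with a chiral borate Lewis acid prepared from B(OPh)3 and enantiopure VANOL (3,3'-diphenyl-2,2'-bi-1-naphthol, antipode selected for the (1R,6R) series) in PhCF3 at rt. Exchange of the 2'-hydroxyl onto boron activates the enone, the E-geometry translates into the trans relationship of C1 and C6, and normal diene polarisation places the side chain on C4. This detour sets out from 3 (with 4) and comes back to the route at 6. It makes no compound outside the compound list: none F0.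

Step 2 (photocycloaddition). The excited chalcone may attack the 1,1-disubstituted terminus of myrcene instead of the vinyl terminus. That loss of regiocontrol leads to a cyclobutane with a quaternary C3, which would have to be removed before step 3 because it would ring-expand to the C3-substituted cyclohexene. Fallback: the diene would be replaced by buta-1,3-diene, whose two termini are equivalent, and the side chain would be built afterwards.
- Chalcone 3 and buta-1,3-diene under the conditions of step 2 should give the vinylcyclobutane (4-{[tert-butyl(dimethyl)silyl]oxy}-2-hydroxy-6-methoxyphenyl)[(1R,2R,3R)-3-ethenyl-2-phenylcyclobutyl]methanone F1.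
- Tsuji–Wacker oxidation (PdCl2, CuCl, O2, DMF/H2O, rt) should convert the vinyl group into the methyl ketone (4-{[tert-butyl(dimethyl)silyl]oxy}-2-hydroxy-6-methoxyphenyl)[(1R,2R,3S)-3-acetyl-2-phenylcyclobutyl]methanone F2.
- Kinetic deprotonation of the methyl group (LiN(i-Pr)2, 2.2 equiv, THF, −78 °C, the first equivalent being taken up by the phenol) and alkylation with prenyl bromide (1-bromo-3-methylbut-2-ene) should give (4-{[tert-butyl(dimethyl)silyl]oxy}-2-hydroxy-6-methoxyphenyl)[(1R,2R,3S)-3-(5-methylhex-4-enoyl)-2-phenylcyclobutyl]methanone F3.
- Wittig methylenation of the alkyl ketone (Ph3PCH3Br, KOt-Bu, THF, 0 °C to rt) should give 5; the aryl ketone is deactivated as its hindered phenoxide.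

Epimerisation at C3 in these operations is immaterial, since C3 becomes trigonal in step 3. The detour sets out from 3 and comes back to the route at 5.

Step 4 (desilylation). Cleavage may be incomplete under the mild bifluoride conditions. Harsher basic or acidic fluoride sources could then cause epimerisation at C1 or addition across the trisubstituted alkenes. Fallback: protection would be omitted altogether. Cardamonin 1 and myrcene 4 would be taken through the photocycloaddition of step 2, relying on the 2'-hydroxy ketone as the only chelating site, to give (2,4-dihydroxy-6-methoxyphenyl)[(1R,2R,3S)-3-(6-methylhepta-1,5-dien-2-yl)-2-phenylcyclobutyl]methanone F4. Heating F4 under the conditions of step 3 should give the target directly. The detour sets out from 1 and comes back to the route at 7.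

Further compounds
F0 | step 3 | none | none
F1 | step 2 | (4-{[tert-butyl(dimethyl)silyl]oxy}-2-hydroxy-6-methoxyphenyl)[(1R,2R,3R)-3-ethenyl-2-phenylcyclobutyl]methanone | COc1cc(O[Si](C)(C)C(C)(C)C)cc(O)c1C(=O)[C@@H]1C[C@H](C=C)[C@H]1c1ccccc1
F2 | step 2 | (4-{[tert-butyl(dimethyl)silyl]oxy}-2-hydroxy-6-methoxyphenyl)[(1R,2R,3S)-3-acetyl-2-phenylcyclobutyl]methanone | COc1cc(O[Si](C)(C)C(C)(C)C)cc(O)c1C(=O)[C@@H]1C[C@H](C(C)=O)[C@H]1c1ccccc1
F3 | step 2 | (4-{[tert-butyl(dimethyl)silyl]oxy}-2-hydroxy-6-methoxyphenyl)[(1R,2R,3S)-3-(5-methylhex-4-enoyl)-2-phenylcyclobutyl]methanone | COc1cc(O[Si](C)(C)C(C)(C)C)cc(O)c1C(=O)[C@@H]1C[C@H](C(=O)CCC=C(C)C)[C@H]1c1ccccc1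
F4 | step 4 | (2,4-dihydroxy-6-methoxyphenyl)[(1R,2R,3S)-3-(6-methylhepta-1,5-dien-2-yl)-2-phenylcyclobutyl]methanone | COc1cc(O)cc(O)c1C(=O)[C@@H]1C[C@H](C(=C)CCC=C(C)C)[C@H]1c1ccccc1
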